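**Retrosynthetic overview**
1. Target 12 comes from one neutral hydrogenation/hydrogenolysis of the benzyl-protected (E)-allylic alcohol 10. Acid must be avoided at the end, because it would close the tertiary alcohol onto a neighbouring phenol to give a chroman.
2. The C6–side-chain bond comes from a Heck coupling of 6-iodoflavone 8 with 2-methylbut-3-en-2-ol 9. This delivers all five side-chain carbons and the tertiary OH in one piece.
3. The C6–I bond comes from iodination ortho to the free, chelated 5-OH of 7. That OH is exposed by chelation-controlled mono-debenzylation of flavone 6.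
4. Ring C (the pyranone) comes from I2/DMSO oxidative cyclisation of chalcone 4. Chalcone 4 comes from a Claisen–Schmidt condensation of acetophenone 1 (ring A) with aldehyde 2 (ring B).
5. Ring order: rings A and B are bought, and ring C is the only ring formed (step 2).

Assumption: the target has no stereocentre and is achiral, so no enantiocontrol is needed; 1, 2 and 9 are taken as catalogue chemicals.

**Route**

Step 1
Reactants: 1 1-[2,4-bis(benzyloxy)-6-hydroxyphenyl]ethan-1-one; 2 2,4-bis(benzyloxy)benzaldehyde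
Product: 4 (E)-1-[2,4-bis(benzyloxy)-6-hydroxyphenyl]-3-[2,4-bis(benzyloxy)phenyl]prop-2-en-1-one, via aldol adduct 3 (not isolated)
Conditions: KOH (50% aq, excess), EtOH/THF, rt to 40 °C, 48 h; then 1 M HCl
Reagents that add atoms: none
Why: Claisen–Schmidt (crossed aldol) condensation in which only 1 can enolise and 2 is the only aldehyde, so E1cB loss of water from 3 gives the conjugated, favoured E-enone and erases the stereocentre of 3.

Step 2
Reactants: 4 (E)-chalcone from step 1
Product: 6 tetra-O-benzyl flavone [5,7-bis(benzyloxy)-2-[2,4-bis(benzyloxy)phenyl]-4H-chromen-4-one], via flavanone 5 (not isolated)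
Conditions: I2 (10 mol %), DMSO, 130 °C, 3 h
Reagents that add atoms: none
Why: Iodine/DMSO oxidative cyclisation, in which the free 2'-OH adds to the enone (oxa-Michael) to give 5, C3 is iodinated and loses HI to form the γ-pyrone (ring C), DMSO re-oxidises HI to I2, and the benzyl ethers survive the near-neutral medium.

Step 3
Reactants: 6 tetra-O-benzyl flavone
Product: 7 7-(benzyloxy)-2-[2,4-bis(benzyloxy)phenyl]-5-hydroxy-4H-chromen-4-one
Conditions: MgBr2·OEt2 (3 equiv), toluene/Et2O, 80 °C; then 1 M HCl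
Reagents that add atoms: none
Why: Chelation-controlled Lewis-acid ether cleavage, in which only O5 can share magnesium with the C4 carbonyl in a six-membered chelate, so bromide attacks that benzylic carbon alone (SN2) and the other three benzyl ethers stay.

Step 4
Reactants: 7 5-hydroxy-7,2',4'-tribenzyl flavone
Product: 8 7-(benzyloxy)-2-[2,4-bis(benzyloxy)phenyl]-5-hydroxy-6-iodo-4H-chromen-4-one
Conditions: BnMe3N·ICl2 (1.05 equiv), CaCO3, CH2Cl2/MeOH 5:2, rt, dark
Reagents that add atoms: benzyltrimethylammonium dichloroiodate, C[N+](C)(C)Cc1ccccc1.Cl[I-]Cl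
Why: Electrophilic aromatic iodination (SEAr), in which this buffered reagent iodinates phenols but not aryl ethers, so ring B is spared, and the chelated 5-OH steers iodine to its only free ortho position, C6, rather than to C8.

Step 5
Reactants: 8 6-iodoflavone; 9 2-methylbut-3-en-2-ol
Product: 10 7-(benzyloxy)-2-[2,4-bis(benzyloxy)phenyl]-5-hydroxy-6-[(E)-3-hydroxy-3-methylbut-1-en-1-yl]-4H-chromen-4-one
Conditions: Pd(OAc)2 (10 mol %), Bu4NCl (1 equiv), NaHCO3 (2.5 equiv), 9 (3 equiv), DMF, 80–90 °C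
Reagents that add atoms: none
Why: Mizoroki–Heck reaction under ligand-free Jeffery conditions, in which zerovalent palladium formed in situ inserts into C–I and adds across the terminal alkene, and because the carbinol carbon bears no hydrogen, syn β-hydride elimination can only give the E-styrenyl tertiary allylic alcohol.

Step 6
Reactants: 10 Heck product
Product: 12 target 2-(2,4-dihydroxyphenyl)-5,7-dihydroxy-6-(3-hydroxy-3-methylbutyl)-4H-chromen-4-one, via saturated tribenzyl ether 11 (not isolated)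
Conditions: H2 (1 atm), 10% Pd/C, EtOAc/MeOH 1:1, rt; filter through Celite, no acid
Reagents that add atoms: none
Why: Catalytic hydrogenation followed by hydrogenolysis, in which the disubstituted alkene is saturated first (11) and the three O–benzyl bonds are then cleaved, while the γ-pyrone C2=C3 bond is inert at 1 atm and the neutral medium keeps the tertiary alcohol from ionising; no stereocentre is created.

**Compound list**
1 | 1-[2,4-bis(benzyloxy)-6-hydroxyphenyl]ethan-1-one | CC(=O)c1c(O)cc(OCc2ccccc2)cc1OCc1ccccc1 | starting material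
2 | 2,4-bis(benzyloxy)benzaldehyde | O=Cc1ccc(OCc2ccccc2)cc1OCc1ccccc1 | starting material
3 | racemic 1-[2,4-bis(benzyloxy)-6-hydroxyphenyl]-3-[2,4-bis(benzyloxy)phenyl]-3-hydroxypropan-1-one (aldol adduct, not isolated) | O=C(CC(O)c1ccc(OCc2ccccc2)cc1OCc1ccccc1)c1c(O)cc(OCc2ccccc2)cc1OCc1ccccc1 | intermediate
4 | (E)-1-[2,4-bis(benzyloxy)-6-hydroxyphenyl]-3-[2,4-bis(benzyloxy)phenyl]prop-2-en-1-one | O=C(/C=C/c1ccc(OCc2ccccc2)cc1OCc1ccccc1)c1c(O)cc(OCc2ccccc2)cc1OCc1ccccc1 | intermediate
5 | racemic 5,7-bis(benzyloxy)-2-[2,4-bis(benzyloxy)phenyl]chroman-4-one (flavanone, not isolated) | O=C1CC(c2ccc(OCc3ccccc3)cc2OCc2ccccc2)Oc2cc(OCc3ccccc3)cc(OCc3ccccc3)c21 | intermediate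
6 | 5,7-bis(benzyloxy)-2-[2,4-bis(benzyloxy)phenyl]-4H-chromen-4-one | O=c1cc(-c2ccc(OCc3ccccc3)cc2OCc2ccccc2)oc2cc(OCc3ccccc3)cc(OCc3ccccc3)c12 | intermediate
7 | 7-(benzyloxy)-2-[2,4-bis(benzyloxy)phenyl]-5-hydroxy-4H-chromen-4-one | O=c1cc(-c2ccc(OCc3ccccc3)cc2OCc2ccccc2)oc2cc(OCc3ccccc3)cc(O)c12 | intermediate
8 | 7-(benzyloxy)-2-[2,4-bis(benzyloxy)phenyl]-5-hydroxy-6-iodo-4H-chromen-4-one | O=c1cc(-c2ccc(OCc3ccccc3)cc2OCc2ccccc2)oc2cc(OCc3ccccc3)c(I)c(O)c12 | intermediate
9 | 2-methylbut-3-en-2-ol | CC(C)(O)C=C | starting material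
10 | 7-(benzyloxy)-2-[2,4-bis(benzyloxy)phenyl]-5-hydroxy-6-[(E)-3-hydroxy-3-methylbut-1-en-1-yl]-4H-chromen-4-one | CC(C)(O)/C=C/c1c(OCc2ccccc2)cc2oc(-c3ccc(OCc4ccccc4)cc3OCc3ccccc3)cc(=O)c2c1O | intermediate
11 | 7-(benzyloxy)-2-[2,4-bis(benzyloxy)phenyl]-5-hydroxy-6-(3-hydroxy-3-methylbutyl)-4H-chromen-4-one (not isolated) | CC(C)(O)CCc1c(OCc2ccccc2)cc2oc(-c3ccc(OCc4ccccc4)cc3OCc3ccccc3)cc(=O)c2c1O | intermediate
12 | 2-(2,4-dihydroxyphenyl)-5,7-dihydroxy-6-(3-hydroxy-3-methylbutyl)-4H-chromen-4-one (achiral) | CC(C)(O)CCc1c(O)cc2oc(-c3ccc(O)cc3O)cc(=O)c2c1O | target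

**Totals**
Total step count: 6.
Longest linear sequence: 6 (1 → 4 → 6 → 7 → 8 → 10 → 12).

**Three steps most likely to fail**

Step 4. The risks are iodination at C8 or at C5' of ring B, or di-iodination. The fallback sets out from 7 and comes back to the route at 11, by-passing 8 and 10.
- Compound 7 is O-alkylated at O5 with tert-butyl 2-methylbut-3-en-2-yl carbonate and Pd(PPh3)4 in THF at 0 °C. This gives 7-(benzyloxy)-2-[2,4-bis(benzyloxy)phenyl]-5-[(2-methylbut-3-en-2-yl)oxy]-4H-chromen-4-one F1.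
- Heating in toluene at 110 °C triggers an aromatic Claisen rearrangement. It can deliver carbon only to C6, because C4a is blocked, and it gives 7-(benzyloxy)-2-[2,4-bis(benzyloxy)phenyl]-5-hydroxy-6-(3-methylbut-2-en-1-yl)-4H-chromen-4-one F2.
- Mukaiyama hydration (Co(acac)2, PhSiH3, O2, THF, rt) places OH at the more substituted alkene carbon and gives 11. Here 11 is isolated and then hydrogenolysed under the conditions of step 6.

Step 5. The risks are slow insertion at an aryl iodide flanked by two ortho oxygens, protodeiodination, and dehydrative closure to a chromene or loss of water to a diene. The fallback sets out from 8 and comes back to the route at 12.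
- Compound 8 is benzylated at O5 (BnBr, K2CO3, DMF, 60 °C) to give 5,7-bis(benzyloxy)-2-[2,4-bis(benzyloxy)phenyl]-6-iodo-4H-chromen-4-one F3. With O5 capped, no ortho-OH can close onto an alkyne to give a furan.
- Sonogashira coupling with 2-methylbut-3-yn-2-ol (PdCl2(PPh3)2, CuI, Et3N/DMF, 60 °C) follows. The linear alkyne needs far less room than an alkene insertion. The product is 5,7-bis(benzyloxy)-2-[2,4-bis(benzyloxy)phenyl]-6-(3-hydroxy-3-methylbut-1-yn-1-yl)-4H-chromen-4-one F4.
- H2 over Pd/C in EtOAc/MeOH saturates the alkyne and removes all four benzyl groups to give 12.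

Step 3. The risks are incomplete cleavage or loss of a second benzyl group. The fallback sets out from 6 and comes back to the route at 7.
- All four benzyl ethers are removed (H2, Pd/C, THF/MeOH) to give 2-(2,4-dihydroxyphenyl)-5,7-dihydroxy-4H-chromen-4-one F5.
- The three non-chelated phenols are then re-benzylated with BnBr (3.1 equiv) and K2CO3 in acetone at reflux. The 5-OH is tied to the C4 carbonyl by a hydrogen bond, is the least reactive phenol, and stays free, which gives 7.

Further compounds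
F1 | step 4 | 7-(benzyloxy)-2-[2,4-bis(benzyloxy)phenyl]-5-[(2-methylbut-3-en-2-yl)oxy]-4H-chromen-4-one | C=CC(C)(C)Oc1cc(OCc2ccccc2)cc2oc(-c3ccc(OCc4ccccc4)cc3OCc3ccccc3)cc(=O)c12
F2 | step 4 | 7-(benzyloxy)-2-[2,4-bis(benzyloxy)phenyl]-5-hydroxy-6-(3-methylbut-2-en-1-yl)-4H-chromen-4-one | CC(C)=CCc1c(OCc2ccccc2)cc2oc(-c3ccc(OCc4ccccc4)cc3OCc3ccccc3)cc(=O)c2c1O
F3 | step 5 | 5,7-bis(benzyloxy)-2-[2,4-bis(benzyloxy)phenyl]-6-iodo-4H-chromen-4-one | O=c1cc(-c2ccc(OCc3ccccc3)cc2OCc2ccccc2)oc2cc(OCc3ccccc3)c(I)c(OCc3ccccc3)c12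
F4 | step 5 | 5,7-bis(benzyloxy)-2-[2,4-bis(benzyloxy)phenyl]-6-(3-hydroxy-3-methylbut-1-yn-1-yl)-4H-chromen-4-one | CC(C)(O)C#Cc1c(OCc2ccccc2)cc2oc(-c3ccc(OCc4ccccc4)cc3OCc3ccccc3)cc(=O)c2c1OCc1ccccc1
F5 | step 3 | 2-(2,4-dihydroxyphenyl)-5,7-dihydroxy-4H-chromen-4-one | O=c1cc(-c2ccc(O)cc2O)oc2cc(O)cc(O)c12
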